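The constant to read first is the second-order one for E taking up J, read from D and Q together, the products seen of what E has lost.

in all of them: E 0.38 M

|  | J | remark | time |
|---|---|---|---|
| Monday's | 0.34 M | run made earlier |  |
| Tuesday's | 0.69 M | run made earlier |  |
| Saturday's | 1.1 M | run made earlier |  |
| red | 0.380 M |  | 80 min |
| teal | 0.570 M |  | 80 min |
| green | 1.14 M |  | 80 min |

- Monday's (time / min: D / %, Q / %): 8.00: 1, 0; 15.0: 6, 0; 25.0: 15, 0; 30.0: 15, 0; 40.0: 17, 0
- Tuesday's (time / min: D / %, Q / %): 3.00: 0, 0; 6.00: 3, 0; 12.0: 12, 0; 20.0: 15, 4; 40.0: 28, 1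
- Saturday's (time / min: D / %, Q / %): 3.00: 4, 1; 6.00: 10, 0; 12.0: 16, 2; 20.0: 22, 3; 40.0: 40, 3

(standard deviation of a reading: 2 percentage points)



* final D, as a percentage of the E charged, for each flask in turn (red, teal, green)

At Saturday's 40.0 min, D and Q stand at 43.0% of the E charged. Treating E as decaying pseudo-first-order at the charged c_J, the logarithm of E's remaining share, sign reversed, divided by c_J and by the time, gives a reading of 2.13 × 10⁻⁴ L mol⁻¹ s⁻¹, the turnover constant k. On Monday's run the same k reckons 15.9% at 40.0 min, against 17.0% read, with a scatter of 2 percentage points per reading.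

Two times are then held against each other: the lifetime of E, one over k times c_J, and the 80 min that the flask stands. The lifetime is 206 min in red and 137 min in teal, longer than the standing time, and 68.7 min in green, shorter than it. One minus exp of minus their ratio gives my own reckoning of E turned over: 32.2%, 44.2% and 68.8%, with D somewhat below these by what has passed to Q.

The forecast differs, giving D as 22%, 34% and 60%, with red at a “near-plateau”.

The flasks give D as 29.2%, 39.0% and 55.2%.

    E + J → D + Z (k = 2.50 × 10⁻⁴ L mol⁻¹ s⁻¹)
    J + Q → G (k = 2.40 × 10⁻⁴ L mol⁻¹ s⁻¹)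
    J + D ⇌ Q + Z (K = 2.30, k = 8.10 × 10⁻⁵ L mol⁻¹ s⁻¹)

Red shows no plateau, its D going from 17.9% at 40.0 min to 29.2% at 80.0 min. Red's reckoned turnover of 32.2% stands against 31.1% of E actually gone, and green's 68.8% against 68.2%. Being read early accounts for part of what teal's D lacks, 37% of what is missing: teal holds 39.0% at 80 min and, ten times later, 61.4%.

Readings and results come from a simulation for an exercise; scatter was added.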